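## Structural features

The target is a trans-fused hydroazulene (daucane) diester: cyclopentane ring A (C1, C2, C3, C4, C10) shares the C4–C10 bond with cycloheptene ring B (C4 to C10 through C5–C9), which holds the trisubstituted C7=C8 olefin. Five stereocentres form one unbroken array (C1–C10–C4–C3 and C4–C5). The C1 oxygen, the C10 methyl and the C3 hydroxyl lie on one face of ring A (β), the C3 isopropyl group and the C4 hydrogen on the other (α), and the C5 oxygen is anti to the C3 hydroxyl; the absolute configuration is 1R,3R,4S,5S,10R in this numbering. C10 is quaternary, C3 is a fully substituted carbinol, and the three oxygens end as three different functions: a (Z)-2-methylbut-2-enoate on C1, a free tertiary alcohol on C3 and a 4-methoxybenzoate on C5. The fragile elements are the Z-enoate (it isomerises to the E ester under nucleophilic or basic acylation), the C7=C8 olefin (β,γ to C5 whenever C5 is a ketone, so it can slip into conjugation) and the C3–C4–C5 array (an aldol at the ketone stage, open to retro-aldol cleavage and β-elimination). The real difficulty is the trans ring fusion between a quaternary carbon and a methine flanked by two oxygenated carbons. The key step uses the fact that C5 is at carbonyl level with C8 as its former α-carbon: C6–C7(CH3)=C8 is then a but-2-ynoate unit inserted into the C5–C8 bond of a cyclopentanone (C4, C5, C8, C9, C10), so ring B can be grown from a cis-fused diquinane in which C1, C3 and C10 are already set.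

## Logic of the disconnections

34 to 31 and 32: the C1–O acyl bond is cut first because the Z-enoate is the most fragile group and should meet no further reagent. This leaves a diol with one secondary and one tertiary hydroxyl. The forward step must acylate without Z/E isomerisation.

31 to 30, then to 28 and 29: the C1 O–Si bond and the C5–O acyl bond are cut. Keeping C1 silylated until C5 is acylated is what distinguishes the two secondary alcohols. The forward acylation has only to prefer the secondary C5 hydroxyl over the tertiary C3 hydroxyl.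

28 to 27, then to 26: the C5–H bond is cut back to a ketone, and the C3 O–Si bond is restored. The C5 centre is then set from the free C3 hydroxyl by internal hydride delivery (1,3-anti). This demands delivery on the face of C5 that the C10 methyl flanks, where an external hydride would not go.

26 to 24: the C4–H bond is the only change (epimerisation through the C5 ketone). It converts the trans fusion into the cis fusion that a diquinane can supply. The forward step must equilibrate C4 without losing the C7=C8 position, so it is run through the extended dienolate and ended by kinetic protonation at C6, with the C3 oxygen silylated to shut off retro-aldol cleavage.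

24 to 22: the C6–carboxyl bond and the enol O–Si bond are restored. The ester is the activating group of the alkyne and is chosen so that it can later be removed at ambient temperature without base.

22 to 17 and 20 (key disconnection): the C5–C6 and C7–C8 bonds are cut and C5–C8 is re-formed, a two-carbon ring contraction. The seven-membered ring problem becomes a cyclopentanone problem on a rigid cis-diquinane. The forward step needs the enol ether on the C8 side and Michael regiochemistry at the alkyne.

20 to 18 and 19: the ester C–O bond; both pieces are commercial.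

17 to 15, then to 14: the two O–Si bonds (enol ether, C3 ether). The demand is kinetic deprotonation at C8, not at the crowded C4.

14 to 13, then to 11: the C5–O and C4–H bonds are cut back to the C4=C5 olefin. One olefin supplies both the C5 oxygen and the C4 hydrogen. The regiochemistry is fixed by substitution; the ring fusion can relax to cis at the ketone stage.

11 to 10: the C3–isopropyl bond is cut at the enone. In a saturated cis-fused ketone a nucleophile would be expected on the convex face, which would give the C3 epimer. In 10, C4 is sp2 and the only axial group near C3 is the β C10 methyl, so the nucleophile must enter α.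

10 to 7: the C4=C5 bond (aldol condensation) is cut, leaving a monocyclic keto acetal. The forward closure is funnelled by irreversible dehydration.

7 to 3 and 4: the C10–C9 bond is cut. Conjugate addition anti to the C1 silyloxy group creates the quaternary centre with the methyl cis to the C1 oxygen.

3 to 2, then to 1: the C10–CH3 bond is cut and the enone restored. The chiral-pool enone 1 supplies C1.

## Other disconnections considered

Alternative 1: The cut removes the C10–CH3 and C3–C4 bonds. The substrate is the cyclohepta-2,5-dienone A1 with the C1–C2–C3 isopropyl ketone chain on C10. In the forward step Me3Al A2 transfers methyl to C10 under Cu(O2CC4H3S) A3 and a chiral phosphoramidite ligand, and the resulting aluminium enolate closes from C4 onto the C3 ketone to give the trans-fused aldol A4.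
- In favour: two bonds, ring A and three stereocentres (C10, C4, C3) form in one step. A closed aldol transition state with aluminium bridging the C5 and C3 oxygens gives the trans fusion and the C3 hydroxyl cis to C5 directly. The chosen plan has to correct C4 afterwards, so on this point the alternative is better. A4 is the methoxymethyl analogue of 27, so the endgame is equal.
- Against: A1 is a skipped dienone that can tautomerise or move into conjugation, and it must first be made in enantiopure form. The conjugate addition has to build a quaternary centre next to an existing stereocentre (matched or mismatched with the ligand). The side-chain ketone is itself a target for A2.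
- Comparison: the chosen plan takes C1 and C10 from substrate-controlled additions to a chiral-pool enone, which is more predictable, and pays for it with the cis fusion.

Alternative 2: The cut removes the C4–C10 and C4–C5 bonds. In the forward step the diazo ketone A5 with Rh2(OAc)4 A6 adds its carbene carbon across the ipso–ortho bond of the tolyl ring (intramolecular Buchner reaction), the norcaradiene opens, and a tertiary amine brings the triene into conjugation to give azulenone A7.
- In favour: both rings come from a simple arene in one step, the symmetric tolyl group removes any regiochemical question, and the C7 methyl is in place from the start. For ring construction this is shorter than the chosen plan and equal in placing the C7 methyl.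
- Against: A7 lacks the C10 methyl, the C3 isopropyl carbinol and the C5 oxygen, and C4 and C10 are sp2. The methyl would have to add to C10 of a cross-conjugated trienone (1,4- against 1,6- or 1,8-addition), and the triene would have to be reduced to the single C7=C8 olefin. The silyloxy carbon of A7 is S, whereas C1 of the target is R with the same substituent ranking. That is workable only if this centre steers the methyl anti onto C10 and is then inverted late (for instance by a Mitsunobu esterification with 32) at a neopentyl-type position.
- Comparison: the chosen plan is longer to the bicycle but has C1, C3 and C10 secured before ring B exists, and needs no redox adjustment of a polyene.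

Key step: step 11

Remark: atom labels C1–C10 are those of the target core and are used for every intermediate; β is the face of ring A that carries the C1 oxygen and the C10 methyl, α the opposite face.
Remark: the ester alkyl group of the ynoate is treated as a spectator; prop-2-enyl (allyl) replaces ethyl so that the ester can be removed by zerovalent palladium at ambient temperature instead of by a hot Krapcho reaction.

## Route

Step 1
Reactants: 1 (R)-4-(tert-butyldimethylsilyloxy)cyclopent-2-en-1-one
Product: 2 trans-4-(tert-butyldimethylsilyloxy)-3-methyl-1-(trimethylsilyloxy)cyclopent-1-ene (C1 oxygen β; C10 methyl α)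
Conditions: MeMgBr, CuBr·SMe2 (5 mol %), TMSCl, THF, −78 °C; Et3N, aq. NaHCO3
Reagents that add atoms: methylmagnesium bromide, C[Mg]Br; chlorotrimethylsilane, C[Si](C)(C)Cl
Why: CuBr·SMe2-catalysed conjugate addition with in situ silylation; methyl enters anti to the C1 silyloxy group and the enolate is trapped regiospecifically as the C3=C4 silyl enol ether. The C10 centre made here is removed again in step 2.

Step 2
Reactants: 2 trans-4-(tert-butyldimethylsilyloxy)-3-methyl-1-(trimethylsilyloxy)cyclopent-1-ene
Product: 3 (R)-4-(tert-butyldimethylsilyloxy)-3-methylcyclopent-2-en-1-one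
Conditions: Pd(OAc)2 (10 mol %), O2 (1 atm), DMSO, 23 °C
Reagents that add atoms: none
Why: Saegusa–Ito oxidation; the palladium enolate at C4 has its only β-hydrogen on C10, so the β-methyl enone forms regiospecifically. The medium is neutral, so the γ-stereocentre C1 is not touched.

Step 3
Reactants: 3 (R)-4-(tert-butyldimethylsilyloxy)-3-methylcyclopent-2-en-1-one; 4 2-(2-bromoethyl)-1,3-dioxolane
Product: 7 4-(tert-butyldimethylsilyloxy)-3-[2-(1,3-dioxolan-2-yl)ethyl]-3-methylcyclopentan-1-one (C10 methyl and C1 oxygen both β), via Grignard reagent 5 (not isolated), via silyl enol ether 6 (not isolated)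
Conditions: 4, Mg, THF, 25 °C; then CuBr·SMe2 (10 mol %), TMSCl, 3, THF, −78 → −30 °C; then 1 M HCl, 0 °C, 10 min
Reagents that add atoms: none
Why: CuBr·SMe2-catalysed, TMSCl-accelerated conjugate addition of a primary Grignard reagent to the β,β-disubstituted enone. Attack anti to the adjacent C1 silyloxy group puts C9 on the α face and leaves the C10 methyl cis to the C1 oxygen. Brief cold acid cleaves only the silyl enol ether.

Step 4
Reactants: 7 4-(tert-butyldimethylsilyloxy)-3-[2-(1,3-dioxolan-2-yl)ethyl]-3-methylcyclopentan-1-one
Product: 10 4-(tert-butyldimethylsilyloxy)-5-methylbicyclo[3.3.0]oct-1(8)-en-2-one (C3 ketone; C4=C5 olefin; C1 oxygen and C10 methyl β), via keto aldehyde 8 (not isolated), via ketol 9 (not isolated)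
Conditions: 2 M HCl (aq), THF, 23 → 45 °C
Reagents that add atoms: none
Why: Acetal hydrolysis followed by acid-catalysed intramolecular aldol condensation (5-enolexo closure of C4 on C5). Dehydration to the conjugated enone is the only irreversible exit, so bridged aldols through C2 or C8 revert and drain into 10.

Step 5
Reactants: 10 4-(tert-butyldimethylsilyloxy)-5-methylbicyclo[3.3.0]oct-1(8)-en-2-one
Product: 11 4-(tert-butyldimethylsilyloxy)-5-methyl-2-(propan-2-yl)bicyclo[3.3.0]oct-1(8)-en-2-ol (C3 hydroxyl β; isopropyl α)
Conditions: iPrMgCl, CeCl3 (anhydrous), THF, −78 °C; aq. NH4Cl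
Reagents that add atoms: isopropylmagnesium chloride, CC(C)[Mg]Cl
Why: Organocerium 1,2-addition to an enolisable enone, without conjugate addition or enolisation toward the β-silyloxy carbon. With C4 sp2, C1 and C9 tilt to the α side of C10 and the only axial group near C3 is the β C10 methyl (the C1 silyloxy group, also β, is pseudo-equatorial), so isopropyl enters from the α face and the new C3 oxygen is β.

Step 6
Reactants: 11 4-(tert-butyldimethylsilyloxy)-5-methyl-2-(propan-2-yl)bicyclo[3.3.0]oct-1(8)-en-2-ol
Product: 13 4-(tert-butyldimethylsilyloxy)-5-methyl-2-(propan-2-yl)bicyclo[3.3.0]octane-2,8-diol (C3 hydroxyl β; C4 hydrogen β; C5 hydroxyl β), via bis-borane adduct 12 (not isolated)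
Conditions: BH3·THF (3 equiv), THF, 0 → 23 °C; then NaOH (aq), H2O2, 0 → 23 °C
Reagents that add atoms: hydrogen peroxide, OO
Why: Hydroboration–oxidation of the trisubstituted olefin; boron goes to the unhindered C5 and hydrogen to C4, syn. Addition on the β face gives the strain-free cis-fused diquinane and meets the small C3–O–B group, not the isopropyl group; the C5 configuration is immaterial because C5 is oxidised next.

Step 7
Reactants: 13 4-(tert-butyldimethylsilyloxy)-5-methyl-2-(propan-2-yl)bicyclo[3.3.0]octane-2,8-diol
Product: 14 6-(tert-butyldimethylsilyloxy)-8-hydroxy-5-methyl-8-(propan-2-yl)bicyclo[3.3.0]octan-2-one (C5 ketone; C3 hydroxyl β; C4 hydrogen β; cis fusion)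
Conditions: Dess–Martin periodinane, CH2Cl2, 0 → 23 °C
Reagents that add atoms: none
Why: Dess–Martin oxidation of the only secondary alcohol; the tertiary C3 hydroxyl cannot be oxidised and the near-neutral medium avoids retro-aldol cleavage. C4 is now α to the ketone, so any trans-fused material from step 6 can relax to the far less strained cis-diquinane.

Step 8
Reactants: 14 6-(tert-butyldimethylsilyloxy)-8-hydroxy-5-methyl-8-(propan-2-yl)bicyclo[3.3.0]octan-2-one
Product: 15 6-(tert-butyldimethylsilyloxy)-5-methyl-8-(propan-2-yl)-8-(triethylsilyloxy)bicyclo[3.3.0]octan-2-one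
Conditions: TESOTf, 2,6-lutidine, CH2Cl2, −78 → 0 °C
Reagents that add atoms: triethylsilyl trifluoromethanesulfonate, CC[Si](CC)(CC)OS(=O)(=O)C(F)(F)F
Why: Silyl triflate silylation of the hindered tertiary alcohol; 2,6-lutidine is too weak a base to enolise the ketone at low temperature. The ether blocks retro-aldol and alkoxide chemistry in the strongly basic and Lewis acidic steps that follow.

Step 9
Reactants: 15 6-(tert-butyldimethylsilyloxy)-5-methyl-8-(propan-2-yl)-8-(triethylsilyloxy)bicyclo[3.3.0]octan-2-one
Product: 17 cis-diquinane trimethylsilyl enol ether (C5–OSiMe3; C5=C8; C1–OSiMe2tBu β; C3–OSiEt3 β; C4 hydrogen β), via lithium enolate 16 (not isolated)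
Conditions: LiN(iPr)2, THF, −78 °C; TMSCl, −78 → 0 °C; Et3N, pentane, aq. NaHCO3
Reagents that add atoms: chlorotrimethylsilane, C[Si](C)(C)Cl
Why: Kinetic enolisation and O-silylation; the amide base takes a C8 methylene hydrogen, not the C4 methine, which is buried between two fully substituted carbons. The enolate carbon C8 has no β-leaving group, so the C3 silyloxy group is safe.

Step 10
Reactants: 18 but-2-ynoic acid; 19 prop-2-en-1-ol
Product: 20 prop-2-enyl but-2-ynoate
Conditions: DCC, DMAP (5 mol %), CH2Cl2, 0 → 23 °C
Reagents that add atoms: none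
Why: Steglich esterification of a commercial ynoic acid with a primary alcohol.

Step 11
Reactants: 17 cis-diquinane trimethylsilyl enol ether; 20 prop-2-enyl but-2-ynoate
Product: 22 prop-2-enyl 1-(tert-butyldimethylsilyloxy)-6,8a-dimethyl-3-(propan-2-yl)-3-(triethylsilyloxy)-4-(trimethylsilyloxy)-1,2,3,3a,8,8a-hexahydroazulene-5-carboxylate (cis ring fusion; C5=C6 and C7=C8), via silyloxycyclobutene 21 (not isolated)
Conditions: EtAlCl2 (1.5 equiv), CH2Cl2, −78 → 0 °C, then 23 °C; pyridine, aq. NaHCO3
Reagents that add atoms: none
Why: EtAlCl2 binds the ester carbonyl of 20 and makes the alkyne a Michael acceptor; the nucleophilic enol ether carbon C8 of 17 adds to the methyl-bearing β-carbon C7, giving an EtAlCl2-bound allenoate tethered to a silyl oxocarbenium ion at C5. The allenoate α-carbon C6 then closes on C5 (4-exo-trig, the C5=O+ bond exocyclic to the new ring) to the silyloxycyclobutene 21, a stepwise (2+2) cycloaddition of the kind established for silyl enol ethers and propiolates. The four-membered ring is only a relay: the C5–C8 bond, flanked by the oxygen donor on C5 and the vinylogous ester acceptor through C7=C6, opens heterolytically (a vinylogous retro-aldol, formally the 4π ring opening that cannot be concerted in this fused bicycle). Ring B therefore arises by two-carbon enlargement of the cyclopentane (C4, C5, C8, C9, C10) and not by an end-to-end closure. No lasting stereocentre is formed: C5 and C8 of 21 return to sp2, and C1, C3, C4 and C10 are spectators under aprotic, non-enolising conditions. Three selectivities are needed: the enol ether on the C8 side (secured in step 9), attack at the alkyne β-carbon (secured by the polarisation of the complexed ynoate) and survival of the silyl ethers (low temperature, pyridine quench). The β-methyl group makes the ynoate less electrophilic than a propiolate, which is why a strong Lewis acid in excess and warming to ambient temperature are chosen.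

Step 12
Reactants: 22 prop-2-enyl 2-silyloxy diene ester
Product: 24 1-(tert-butyldimethylsilyloxy)-6,8a-dimethyl-3-(propan-2-yl)-3-(triethylsilyloxy)-2,3,3a,5,8,8a-hexahydroazulen-4(1H)-one (cis fusion; C4 hydrogen β), via enolised β-keto ester 23 (not isolated)
Conditions: 1 M HCl, THF, 0 °C; then Pd(PPh3)4 (5 mol %), morpholine, THF, 23 °C
Reagents that add atoms: none
Why: Mild hydrolysis of the silyl enol ether, then Tsuji-type deallylation: zerovalent palladium forms a π-allyl complex, morpholine takes the allyl group, and the β-keto acid loses CO2 at ambient temperature. No heat or strong base is involved, so both silyl ethers and the β-silyloxy ketone survive.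

Step 13
Reactants: 24 cis-fused ketone
Product: 26 1-(tert-butyldimethylsilyloxy)-6,8a-dimethyl-3-(propan-2-yl)-3-(triethylsilyloxy)-2,3,3a,5,8,8a-hexahydroazulen-4(1H)-one (trans fusion; C4 hydrogen α), via potassium dienolate 25 (not isolated)
Conditions: KOtBu (10 equiv), tBuOH/THF, 23 °C, argon; then inverse quench into 10 % aq. AcOH, 0 °C
Reagents that add atoms: none
Why: Base-mediated epimerisation coupled with deconjugative kinetic protonation. The small equilibrium fraction of free ketone exchanges at C4 and settles in the trans fusion, where C5 is no longer cis to the isopropyl group. The bulk is held as the extended dienolate (O–C5=C6–C7=C8), which acetic acid protonates at the α-carbon C6, so the olefin is returned to C7=C8 whatever its position before.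

Step 14
Reactants: 26 trans-fused ketone
Product: 27 1-(tert-butyldimethylsilyloxy)-3-hydroxy-6,8a-dimethyl-3-(propan-2-yl)-2,3,3a,5,8,8a-hexahydroazulen-4(1H)-one (trans fusion)
Conditions: HF·pyridine, pyridine, THF, 0 °C
Reagents that add atoms: none
Why: Buffered HF cleaves a triethylsilyl ether much faster than a tert-butyldimethylsilyl ether, and the C1 ether is further shielded by the quaternary C10. The medium is not basic, so neither retro-aldol cleavage nor olefin migration is triggered.

Step 15
Reactants: 27 trans-fused β-hydroxy ketone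
Product: 28 1-(tert-butyldimethylsilyloxy)-6,8a-dimethyl-3-(propan-2-yl)-1,2,3,3a,4,5,8,8a-octahydroazulene-3,4-diol (C5 hydroxyl anti to the C3 hydroxyl)
Conditions: Me4NBH(OAc)3, AcOH/MeCN, −30 → −20 °C
Reagents that add atoms: none
Why: Evans–Saksena reduction; the C3 hydroxyl exchanges onto boron and delivers hydride internally through a chair transition state, giving the 1,3-anti diol. This places the new C5 hydrogen on the face flanked by the C10 methyl, which an external hydride would avoid. The reagent does not reduce ketones that lack a directing hydroxyl and leaves the olefin alone.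

Step 16
Reactants: 28 diol; 29 4-methoxybenzoyl chloride
Product: 30 1-(tert-butyldimethylsilyloxy)-3-hydroxy-6,8a-dimethyl-3-(propan-2-yl)-1,2,3,3a,4,5,8,8a-octahydroazulen-4-yl 4-methoxybenzoate
Conditions: pyridine, DMAP (10 mol %), CH2Cl2, 0 → 23 °C
Reagents that add atoms: none
Why: DMAP-catalysed acylation of the only secondary alcohol; the tertiary C3 hydroxyl is inert under these conditions.

Step 17
Reactants: 30 silyl ether benzoate
Product: 31 (1R,3R,3aS,4S,8aR)-1,3-dihydroxy-6,8a-dimethyl-3-(propan-2-yl)-1,2,3,3a,4,5,8,8a-octahydroazulen-4-yl 4-methoxybenzoate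
Conditions: HF·pyridine, THF, 23 °C
Reagents that add atoms: none
Why: Acidic fluoride desilylation; no alkoxide is formed, so the C5 ester neither migrates nor hydrolyses.

Step 18
Reactants: 31 diol benzoate; 32 (2Z)-2-methylbut-2-enoic acid (angelic acid)
Product: 34 (1R,3R,3aS,4S,8aR)-3-hydroxy-4-[(4-methoxybenzoyl)oxy]-6,8a-dimethyl-3-(propan-2-yl)-1,2,3,3a,4,5,8,8a-octahydroazulen-1-yl (2Z)-2-methylbut-2-enoate, via mixed anhydride 33 (not isolated)
Conditions: 32, 2,4,6-trichlorobenzoyl chloride, Et3N, toluene, 23 °C; then 31, toluene, 75 °C (no DMAP)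
Reagents that add atoms: none
Why: Yamaguchi-type mixed-anhydride acylation run without a nucleophilic catalyst, the mode in which Z-2-methylbut-2-enoates are transferred without isomerisation to the E ester. Only the secondary C1 hydroxyl reacts; the molecule no longer contains a ketone, so warm triethylamine is harmless.

## Compound list

1 | (R)-4-(tert-butyldimethylsilyloxy)cyclopent-2-en-1-one | O=C1C=C[C@H](O[Si](C)(C)C(C)(C)C)C1 | starting material
2 | trans-4-(tert-butyldimethylsilyloxy)-3-methyl-1-(trimethylsilyloxy)cyclopent-1-ene | CC(C)(C)[Si](C)(C)O[C@@H]1CC(O[Si](C)(C)C)=C[C@H]1C | intermediate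
3 | (R)-4-(tert-butyldimethylsilyloxy)-3-methylcyclopent-2-en-1-one | CC(C)(C)[Si](C)(C)O[C@@H]1CC(=O)C=C1C | intermediate
4 | 2-(2-bromoethyl)-1,3-dioxolane | BrCCC1OCCO1 | starting material
5 | 2-(1,3-dioxolan-2-yl)ethylmagnesium bromide (not isolated) | Br[Mg]CCC1OCCO1 | intermediate
6 | 4-(tert-butyldimethylsilyloxy)-3-[2-(1,3-dioxolan-2-yl)ethyl]-3-methyl-1-(trimethylsilyloxy)cyclopent-1-ene (not isolated) | CC(C)(C)[Si](C)(C)O[C@@H]1CC(O[Si](C)(C)C)=C[C@@]1(C)CCC1OCCO1 | intermediate
7 | 4-(tert-butyldimethylsilyloxy)-3-[2-(1,3-dioxolan-2-yl)ethyl]-3-methylcyclopentan-1-one (methyl cis to silyloxy) | CC(C)(C)[Si](C)(C)O[C@@H]1CC(=O)C[C@@]1(C)CCC1OCCO1 | intermediate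
8 | 3-[2-(tert-butyldimethylsilyloxy)-1-methyl-4-oxocyclopentyl]propanal (not isolated) | CC(C)(C)[Si](C)(C)O[C@@H]1CC(=O)C[C@@]1(C)CCC=O | intermediate
9 | cis-4-(tert-butyldimethylsilyloxy)-8-hydroxy-5-methylbicyclo[3.3.0]octan-2-one (C5 configuration open; not isolated) | CC(C)(C)[Si](C)(C)O[C@@H]1CC(=O)[C@H]2C(O)CC[C@]21C | intermediate
10 | 4-(tert-butyldimethylsilyloxy)-5-methylbicyclo[3.3.0]oct-1(8)-en-2-one | CC(C)(C)[Si](C)(C)O[C@@H]1CC(=O)C2=CCC[C@]21C | intermediate
11 | 4-(tert-butyldimethylsilyloxy)-5-methyl-2-(propan-2-yl)bicyclo[3.3.0]oct-1(8)-en-2-ol (C3 hydroxyl β, isopropyl α) | CC(C)(C)[Si](C)(C)O[C@@H]1C[C@@](O)(C(C)C)C2=CCC[C@]21C | intermediate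
12 | bis-borane adduct of 11 (C3–O–BH2, C5–BH2, C4 hydrogen β; not isolated) | CC(C)(C)[Si](C)(C)O[C@@H]1C[C@@](OB)(C(C)C)[C@H]2[C@H](B)CC[C@]21C | intermediate
13 | cis-4-(tert-butyldimethylsilyloxy)-5-methyl-2-(propan-2-yl)bicyclo[3.3.0]octane-2,8-diol | CC(C)(C)[Si](C)(C)O[C@@H]1C[C@@](O)(C(C)C)[C@H]2[C@H](O)CC[C@]21C | intermediate
14 | cis-6-(tert-butyldimethylsilyloxy)-8-hydroxy-5-methyl-8-(propan-2-yl)bicyclo[3.3.0]octan-2-one | CC(C)(C)[Si](C)(C)O[C@@H]1C[C@@](O)(C(C)C)[C@H]2C(=O)CC[C@]21C | intermediate
15 | cis-6-(tert-butyldimethylsilyloxy)-5-methyl-8-(propan-2-yl)-8-(triethylsilyloxy)bicyclo[3.3.0]octan-2-one | CC(C)(C)[Si](C)(C)O[C@@H]1C[C@@](O[Si](CC)(CC)CC)(C(C)C)[C@H]2C(=O)CC[C@]21C | intermediate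
16 | lithium enolate of 15 (C5–OLi, C5=C8; not isolated) | CC(C)(C)[Si](C)(C)O[C@@H]1C[C@@](O[Si](CC)(CC)CC)(C(C)C)[C@H]2C(O[Li])=CC[C@]21C | intermediate
17 | cis-diquinane trimethylsilyl enol ether (C1 and C3 silyl ethers) | CC(C)(C)[Si](C)(C)O[C@@H]1C[C@@](O[Si](CC)(CC)CC)(C(C)C)[C@H]2C(O[Si](C)(C)C)=CC[C@]21C | intermediate
18 | but-2-ynoic acid | CC#CC(=O)O | starting material
19 | prop-2-en-1-ol | C=CCO | starting material
20 | prop-2-enyl but-2-ynoate | CC#CC(=O)OCC=C | intermediate
21 | silyloxycyclobutene adduct (C5–C6 and C7–C8 formed, C5–C8 intact; drawn for addition on the β face; not isolated) | CC(C)(C)[Si](C)(C)O[C@@H]1C[C@@](O[Si](CC)(CC)CC)(C(C)C)[C@H]2[C@]3(O[Si](C)(C)C)C(C(=O)OCC=C)=C(C)[C@@H]3C[C@]21C | intermediate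
22 | prop-2-enyl 1-(tert-butyldimethylsilyloxy)-6,8a-dimethyl-3-(propan-2-yl)-3-(triethylsilyloxy)-4-(trimethylsilyloxy)-1,2,3,3a,8,8a-hexahydroazulene-5-carboxylate (cis fusion) | CC(C)(C)[Si](C)(C)O[C@@H]1C[C@@](O[Si](CC)(CC)CC)(C(C)C)[C@H]2C(O[Si](C)(C)C)=C(C(=O)OCC=C)C(C)=CC[C@]21C | intermediate
23 | prop-2-enyl 4-hydroxy analogue of 22 (enol form of the β-keto ester; not isolated) | CC(C)(C)[Si](C)(C)O[C@@H]1C[C@@](O[Si](CC)(CC)CC)(C(C)C)[C@H]2C(O)=C(C(=O)OCC=C)C(C)=CC[C@]21C | intermediate
24 | cis-fused 1-(tert-butyldimethylsilyloxy)-6,8a-dimethyl-3-(propan-2-yl)-3-(triethylsilyloxy)-2,3,3a,5,8,8a-hexahydroazulen-4(1H)-one | CC(C)(C)[Si](C)(C)O[C@@H]1C[C@@](O[Si](CC)(CC)CC)(C(C)C)[C@H]2C(=O)CC(C)=CC[C@]21C | intermediate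
25 | potassium dienolate of 26 (C5–OK, C5=C6, C7=C8; not isolated) | CC(C)(C)[Si](C)(C)O[C@@H]1C[C@@](O[Si](CC)(CC)CC)(C(C)C)[C@@H]2C(O[K])=CC(C)=CC[C@]21C | intermediate
26 | trans-fused 1-(tert-butyldimethylsilyloxy)-6,8a-dimethyl-3-(propan-2-yl)-3-(triethylsilyloxy)-2,3,3a,5,8,8a-hexahydroazulen-4(1H)-one | CC(C)(C)[Si](C)(C)O[C@@H]1C[C@@](O[Si](CC)(CC)CC)(C(C)C)[C@@H]2C(=O)CC(C)=CC[C@]21C | intermediate
27 | trans-fused 1-(tert-butyldimethylsilyloxy)-3-hydroxy-6,8a-dimethyl-3-(propan-2-yl)-2,3,3a,5,8,8a-hexahydroazulen-4(1H)-one | CC(C)(C)[Si](C)(C)O[C@@H]1C[C@@](O)(C(C)C)[C@@H]2C(=O)CC(C)=CC[C@]21C | intermediate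
28 | 1-(tert-butyldimethylsilyloxy)-6,8a-dimethyl-3-(propan-2-yl)-1,2,3,3a,4,5,8,8a-octahydroazulene-3,4-diol (target configuration at all five centres) | CC(C)(C)[Si](C)(C)O[C@@H]1C[C@@](O)(C(C)C)[C@@H]2[C@@H](O)CC(C)=CC[C@]21C | intermediate
29 | 4-methoxybenzoyl chloride | COc1ccc(cc1)C(Cl)=O | starting material
30 | 1-(tert-butyldimethylsilyloxy)-3-hydroxy-6,8a-dimethyl-3-(propan-2-yl)-1,2,3,3a,4,5,8,8a-octahydroazulen-4-yl 4-methoxybenzoate | CC(C)(C)[Si](C)(C)O[C@@H]1C[C@@](O)(C(C)C)[C@@H]2[C@@H](OC(=O)c3ccc(OC)cc3)CC(C)=CC[C@]21C | intermediate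
31 | (1R,3R,3aS,4S,8aR)-1,3-dihydroxy-6,8a-dimethyl-3-(propan-2-yl)-1,2,3,3a,4,5,8,8a-octahydroazulen-4-yl 4-methoxybenzoate | O[C@@H]1C[C@@](O)(C(C)C)[C@@H]2[C@@H](OC(=O)c3ccc(OC)cc3)CC(C)=CC[C@]21C | intermediate
32 | (2Z)-2-methylbut-2-enoic acid | C/C=C(/C)C(=O)O | starting material
33 | (2Z)-2-methylbut-2-enoic 2,4,6-trichlorobenzoic anhydride (not isolated) | C/C=C(/C)C(=O)OC(=O)c1c(Cl)cc(Cl)cc1Cl | intermediate
34 | (1R,3R,3aS,4S,8aR)-3-hydroxy-4-[(4-methoxybenzoyl)oxy]-6,8a-dimethyl-3-(propan-2-yl)-1,2,3,3a,4,5,8,8a-octahydroazulen-1-yl (2Z)-2-methylbut-2-enoate | C/C=C(/C)C(=O)O[C@@H]1C[C@@](O)(C(C)C)[C@@H]2[C@@H](OC(=O)c3ccc(OC)cc3)CC(C)=CC[C@]21C | target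

## Step count and least certain steps

Total: 18 steps. Longest linear sequence: 17 steps (1 to 34 through steps 1–9 and 11–18; step 10 is a one-step side branch).

Step 11 (key step). The most likely failure is that the second bond does not form. After the Michael step the zwitterion may lose its silyl group instead of closing on C5, which is crowded by the C3 substituents. Alternatively, the β-methyl ynoate may be too unreactive, so that the Lewis acid cleaves the enol ether first. The fallback abandons Lewis-acid activation and sets out from ketone 15. Condensation with pyrrolidine (TsOH cat., toluene, water removal) gives the pyrrolidine enamine F1. Heating F1 with 20 (MeCN or toluene, 80–110 °C) uses the thermal enamine–alkynoate (2+2) addition and ring enlargement, in which the iminium ion cannot be lost the way a silyl group can. The ring-enlarged dienamine ester F2 is hydrolysed with aqueous acetic acid to 23, where the route is rejoined (second stage of step 12).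

Step 13. Three processes threaten it: β-elimination of the C3 silyloxy group from the transient C4 enolate, incomplete equilibration at C4 if the trans preference is small while C3 is silylated, and partial γ-protonation on quench. The fallback separates the tasks and sets out from 24.
- HF·pyridine removes the triethylsilyl group to give the cis hydroxy ketone F3.
- DBU in toluene at 23 °C equilibrates C4; hydroxide is no leaving group here and the C3–OH···O=C5 hydrogen bond favours the trans fusion. The product is expected as 27 mixed with its conjugated isomer F4.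
- TMSOTf/Et3N converts both into the bis-silylated dienol ether F5.
- MeLi (THF, −78 °C) releases the lithium dienolate regiospecifically, acetic acid at −78 °C protonates C6, and citric acid in methanol removes the tertiary trimethylsilyl ether.
The sequence comes back at 27 (step 15).

Step 15. The risk is poor facial selectivity. Internal delivery has to occur on the face of C5 that the C10 methyl flanks, so external reduction on the open face may compete and lead to the C5 epimer. The fallback makes use of that bias and sets out from 27. An external hydride (NaBH4 in MeOH, or LiBH(sBu)3 in THF, −78 °C) should attack the open face and give the C5-epimeric diol F6. A Mitsunobu esterification (4-methoxybenzoic acid, PPh3, diisopropyl azodicarboxylate, toluene) then installs the benzoate with inversion, the nucleophile arriving on the unhindered face. The route is rejoined at 30 (step 17).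

Step 4. Prolonged aqueous acid may cleave the C1 silyl ether or eliminate silanol from the β-silyloxy ketone before the condensation is complete. The fallback avoids aqueous acid and sets out from 3. Conjugate addition of but-3-enylmagnesium bromide (CuBr·SMe2, TMSCl, THF) gives the butenyl ketone F7. Ozonolysis (O3, CH2Cl2, −78 °C; PPh3) gives keto aldehyde 8, and piperidinium acetate in toluene at 60 °C closes it to 10, where the route is rejoined (step 5).

Step 18. The Z acyl group may isomerise to the E ester during activation, and acylation of the neopentyl-type C1 hydroxyl may be slow enough to let this happen. The fallback builds the Z olefin on the ester and sets out from 31. Esterification with 2-[bis(2,2,2-trifluoroethoxy)phosphoryl]propanoic acid (DCC, DMAP cat., CH2Cl2) gives the phosphonopropanoate F8. A Still–Gennari olefination (KN(SiMe3)2, 18-crown-6, THF, −78 °C, acetaldehyde) gives the Z-2-methylbut-2-enoate, that is 34, directly.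

## Further compounds

F1 | step 11 | pyrrolidine enamine of 15 (C5–N, C5=C8) | CC(C)(C)[Si](C)(C)O[C@@H]1C[C@@](O[Si](CC)(CC)CC)(C(C)C)[C@H]2C(N3CCCC3)=CC[C@]21C
F2 | step 11 | ring-enlarged dienamine ester (4-pyrrolidin-1-yl analogue of 22) | CC(C)(C)[Si](C)(C)O[C@@H]1C[C@@](O[Si](CC)(CC)CC)(C(C)C)[C@H]2C(N3CCCC3)=C(C(=O)OCC=C)C(C)=CC[C@]21C
F3 | step 13 | cis-fused 1-(tert-butyldimethylsilyloxy)-3-hydroxy-6,8a-dimethyl-3-(propan-2-yl)-2,3,3a,5,8,8a-hexahydroazulen-4(1H)-one | CC(C)(C)[Si](C)(C)O[C@@H]1C[C@@](O)(C(C)C)[C@H]2C(=O)CC(C)=CC[C@]21C
F4 | step 13 | trans-fused conjugated isomer of 27 (C6=C7 olefin) | CC(C)(C)[Si](C)(C)O[C@@H]1C[C@@](O)(C(C)C)[C@@H]2C(=O)C=C(C)CC[C@]21C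
F5 | step 13 | trans-fused dienol bis(trimethylsilyl) ether (C3–OSiMe3, C5–OSiMe3, C5=C6, C7=C8) | CC(C)(C)[Si](C)(C)O[C@@H]1C[C@@](O[Si](C)(C)C)(C(C)C)[C@@H]2C(O[Si](C)(C)C)=CC(C)=CC[C@]21C
F6 | step 15 | C5 epimer of 28 | CC(C)(C)[Si](C)(C)O[C@@H]1C[C@@](O)(C(C)C)[C@@H]2[C@H](O)CC(C)=CC[C@]21C
F7 | step 4 | 3-(but-3-enyl)-4-(tert-butyldimethylsilyloxy)-3-methylcyclopentan-1-one (methyl cis to silyloxy) | CC(C)(C)[Si](C)(C)O[C@@H]1CC(=O)C[C@@]1(C)CCC=C
F8 | step 18 | C1 2-[bis(2,2,2-trifluoroethoxy)phosphoryl]propanoate of 31 | CC(C(=O)O[C@@H]1C[C@@](O)(C(C)C)[C@@H]2[C@@H](OC(=O)c3ccc(OC)cc3)CC(C)=CC[C@]21C)P(=O)(OCC(F)(F)F)OCC(F)(F)F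
A1 | alternative 1 | (R)-3-[1-(methoxymethoxy)-4-methyl-3-oxopentyl]-6-methylcyclohepta-2,5-dien-1-one | COCO[C@H](CC(=O)C(C)C)C1=CC(=O)CC(C)=CC1
A2 | alternative 1 | trimethylaluminium | C[Al](C)C
A3 | alternative 1 | copper thiophene-2-carboxylate | [Cu+].[O-]C(=O)c1cccs1
A4 | alternative 1 | trans-fused bicyclic aldol (C3 carbinol, C5 ketone, C1 methoxymethyl ether) | COCO[C@@H]1C[C@@](O)(C(C)C)[C@@H]2C(=O)CC(C)=CC[C@]21C
A5 | alternative 2 | (S)-4-(tert-butyldimethylsilyloxy)-1-diazo-4-(4-methylphenyl)butan-2-one | [N-]=[N+]=CC(=O)C[C@H](O[Si](C)(C)C(C)(C)C)c1ccc(C)cc1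
A6 | alternative 2 | dirhodium tetraacetate | CC(=O)[O-].CC(=O)[O-].CC(=O)[O-].CC(=O)[O-].[Rh+2].[Rh+2]
A7 | alternative 2 | (S)-3-(tert-butyldimethylsilyloxy)-6-methyl-3,4-dihydro-2H-azulen-1-one | O=C1C[C@H](O[Si](C)(C)C(C)(C)C)C2=C1C=CC(C)=CC2
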